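**Plan**
- Retrosynthesis: the C4–OMe bond is cut first (methanol capture of an aryloxycarbenium ion released from a C4 acetyl group), then the ring is cut at C5–C6 and C3–C4.
- Enabling feature: the ring is a 3-methoxycyclohex-2-enone. C1 (C=O), C2, C3 (OMe) and C6 (allyl) are the four carbons of a 1,1-dimethoxy-3-silyloxydiene; C4 (ketal) and C5 are the C=C of a 2-aryloxy enone that already carries the aryl ether oxygen.
- Forward, enone arm: 3,4-dimethoxyphenol is O-allylated, rearranged (Claisen), and converted by O–H insertion and olefination into the 2-aryloxy enone. Diene arm: pent-4-enoyl chloride acylates 1,1-dimethoxyethene and the ketone is silylated to the triene.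
- The copper bis(oxazoline) [4+2] cycloaddition closes the only ring made in the route; oxime formation and Beckmann fragmentation in methanol then turn C4–acetyl into C4–OMe.
- Stereochemistry: C6 (S) comes from the catalyst-controlled cycloaddition; C4 (R) comes from axial addition of methanol trans to the C6 allyl group.

Key step: step 7

Assumption: the ligand is taken to act by analogy with the square-planar two-point-binding model; its two enantiomers are equally available, and the one that gives the (6S) series is to be established from the adduct of the first run.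

Step 1
Reactants: 1 3,4-dimethoxyphenol
Product: 2 4-(allyloxy)-1,2-dimethoxybenzene
Conditions: allyl bromide, K2CO3, acetone, reflux
Reagents that add atoms: allyl bromide, C=CCBr
Why: Williamson ether synthesis; the phenoxide should displace bromide from the unhindered allylic halide.

Step 2
Reactants: 2 4-(allyloxy)-1,2-dimethoxybenzene
Product: 4 2-allyl-4,5-dimethoxyphenol, via Claisen dienone 3 (not isolated)
Conditions: N,N-diethylaniline, 200 °C
Reagents that add atoms: none
Why: Aromatic Claisen rearrangement; the [3,3] shift should go to the free ortho carbon para to the 3-methoxy group rather than to the crowded carbon between the two oxygens, and the dienone tautomerises to the phenol.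

Step 3
Reactants: 4 2-allyl-4,5-dimethoxyphenol; 5 dimethyl (1-diazo-2-oxopropyl)phosphonate
Product: 6 dimethyl [1-(2-allyl-4,5-dimethoxyphenoxy)-2-oxopropyl]phosphonate (racemic)
Conditions: Rh2(OAc)4 (2 mol %), toluene, 80 °C, slow addition of 5
Reagents that add atoms: none
Why: Rhodium-carbenoid O–H insertion; capture of the acceptor-substituted carbenoid by the phenol oxygen (oxonium ylide, then proton shift) should outrun cyclopropanation of the allyl group.

Step 4
Reactants: 6 dimethyl [1-(2-allyl-4,5-dimethoxyphenoxy)-2-oxopropyl]phosphonate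
Product: 7 3-(2-allyl-4,5-dimethoxyphenoxy)but-3-en-2-one
Conditions: aq. HCHO (37%), K2CO3, THF–H2O, 0 °C → rt
Reagents that add atoms: formaldehyde, C=O
Why: Horner–Wadsworth–Emmons olefination with formaldehyde; the phosphonate carbon becomes the aryloxy-bearing alkene carbon, so the position of the methylene group is fixed by construction.

Step 5
Reactants: 8 pent-4-enoyl chloride; 9 1,1-dimethoxyethene (2.2 equiv)
Product: 10 1,1-dimethoxyhepta-1,6-dien-3-one
Conditions: Et2O, 0 °C → rt, exclusion of moisture
Reagents that add atoms: none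
Why: C-acylation of the electron-rich ketene acetal by the acid chloride followed by loss of HCl, which the second equivalent of 9 should take up as methyl acetate and chloromethane.

Step 6
Reactants: 10 1,1-dimethoxyhepta-1,6-dien-3-one
Product: 11 (3Z)-1,1-dimethoxy-3-(trimethylsilyloxy)hepta-1,3,6-triene
Conditions: Me3SiOTf, Et3N, Et2O, 0 °C; used directly after filtration and concentration
Reagents that add atoms: trimethylsilyl trifluoromethanesulfonate, C[Si](C)(C)OS(=O)(=O)C(F)(F)F
Why: Soft enolisation and O-silylation at the only enolisable position (C4); the thermodynamically preferred (3Z) silyl dienol ether is expected, with the allyl group cis to OSi and therefore pointing outward in the s-cis diene.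

Step 7
Reactants: 7 3-(2-allyl-4,5-dimethoxyphenoxy)but-3-en-2-one; 11 (3Z)-1,1-dimethoxy-3-(trimethylsilyloxy)hepta-1,3,6-triene (1.5 equiv)
Product: 13 (4R,6S)-4-acetyl-6-allyl-4-(2-allyl-4,5-dimethoxyphenoxy)-3-methoxycyclohex-2-en-1-one, via silyl enol ether cycloadduct 12 (not isolated)
Conditions: Cu(OTf)2 (10 mol %), C2-symmetric 2,2'-(propane-2,2-diyl)bis(4-tert-butyl-4,5-dihydrooxazole) (11 mol %, as whichever enantiomer delivers (4R,6S)-13), 4 Å MS, CH2Cl2, −78 → −40 °C; then 0.01 M HCl, THF–H2O, 0 °C; silica chromatography
Reagents that add atoms: none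
Why: Proposed new method: enone 7 is expected to bind the bis(oxazoline) complex of divalent copper through its carbonyl and aryl ether oxygens in a five-membered chelate, and the polarised diene 11 then adds by an asynchronous [4+2] cycloaddition (limiting case: Mukaiyama–Michael addition then Michael closure), its allyl-bearing terminus bonding to the enone CH2 (C5–C6) before the ketene-acetal carbon bonds to the aryloxy carbon (C3–C4); the closest known reactions are Lewis-acid Diels–Alder and double Michael additions of 1,1-dialkoxy-3-silyloxydienes to enones and copper bis(oxazoline) Diels–Alder reactions of two-point-binding dienophiles. The one six-membered ring closes as the [4+2] event across the enone C=C, or as a 6-endo-trig closure if the path is stepwise. C4 is set by the enone face left open by the ligand tert-butyl groups, relayed through the coordinated aryloxy group, and C6 follows from that face together with the (3Z) diene geometry and the carbonyl-exo, aryloxy-endo approach, which places OAr cis to allyl. Regiochemistry should need no help beyond the push of the 3-silyloxy and 1,1-dimethoxy groups toward the allyl-bearing terminus and the pull of the acetyl group on the enone CH2. The step needs enone-face and exo selectivity together, because the C6 epimer formed on the same enone face has the (6R) configuration; it is a diastereomer and is to be removed by chromatography here, before C4 is ionised. Dilute acid then hydrolyses the silyl enol ether and expels one methanol, which fixes the enol ether at C3.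

Step 8
Reactants: 13 (4R,6S)-4-acetyl-6-allyl-4-(2-allyl-4,5-dimethoxyphenoxy)-3-methoxycyclohex-2-en-1-one
Product: 14 (4S,6S)-6-allyl-4-(2-allyl-4,5-dimethoxyphenoxy)-4-[(1E)-N-hydroxyethanimidoyl]-3-methoxycyclohex-2-en-1-one
Conditions: NH2OH·HCl, NaOAc, MeOH, rt
Reagents that add atoms: hydroxylamine hydrochloride, NO.Cl
Why: Oxime formation; the unconjugated methyl ketone should condense much faster than the deactivated vinylogous ester, whose C3 is shielded by the quaternary C4, and the hydroxyl should settle anti to the quaternary carbon (E); no bond to C4 changes, the descriptor changes only through ligand priorities.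

Step 9
Reactants: 14 (4S,6S)-6-allyl-4-(2-allyl-4,5-dimethoxyphenoxy)-4-[(1E)-N-hydroxyethanimidoyl]-3-methoxycyclohex-2-en-1-one
Product: 17 (4R,6S)-6-allyl-4-(2-allyl-4,5-dimethoxyphenoxy)-3,4-dimethoxycyclohex-2-en-1-one, via oxime mesylate 15 (not isolated), via aryloxycarbenium methanesulfonate 16 (not isolated)
Conditions: MsCl, Et3N, CH2Cl2, −40 °C; then MeOH (excess), −40 °C → rt
Reagents that add atoms: methanol, CO
Why: Beckmann fragmentation of an α-oxygenated ketoxime; in the (E)-oxime mesylate the C4–C bond is anti to N–O, so the aryloxy lone pair should expel acetonitrile and methanesulfonate, and methanol should add axially to the aryloxycarbenium ion on the half-chair with the C6 allyl group pseudo-equatorial, that is trans to allyl, setting (4R).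

**Compound list**
1 | 3,4-dimethoxyphenol | COc1ccc(O)cc1OC | starting material
2 | 4-(allyloxy)-1,2-dimethoxybenzene | C=CCOc1ccc(OC)c(OC)c1 | intermediate
3 | 6-allyl-3,4-dimethoxycyclohexa-2,4-dien-1-one (Claisen dienone, not isolated) | C=CCC1C=C(OC)C(OC)=CC1=O | intermediate
4 | 2-allyl-4,5-dimethoxyphenol | C=CCc1cc(OC)c(OC)cc1O | intermediate
5 | dimethyl (1-diazo-2-oxopropyl)phosphonate | CC(=O)C(=[N+]=[N-])P(=O)(OC)OC | starting material
6 | dimethyl [1-(2-allyl-4,5-dimethoxyphenoxy)-2-oxopropyl]phosphonate (racemic) | C=CCc1cc(OC)c(OC)cc1OC(C(C)=O)P(=O)(OC)OC | intermediate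
7 | 3-(2-allyl-4,5-dimethoxyphenoxy)but-3-en-2-one | C=CCc1cc(OC)c(OC)cc1OC(=C)C(C)=O | intermediate
8 | pent-4-enoyl chloride | C=CCCC(Cl)=O | starting material
9 | 1,1-dimethoxyethene | C=C(OC)OC | starting material
10 | 1,1-dimethoxyhepta-1,6-dien-3-one | C=CCCC(=O)C=C(OC)OC | intermediate
11 | (3Z)-1,1-dimethoxy-3-(trimethylsilyloxy)hepta-1,3,6-triene | C=CC/C=C(/C=C(OC)OC)O[Si](C)(C)C | intermediate
12 | 1-[(1S,5S)-5-allyl-1-(2-allyl-4,5-dimethoxyphenoxy)-2,2-dimethoxy-4-(trimethylsilyloxy)cyclohex-3-en-1-yl]ethan-1-one (cycloadduct, not isolated) | C=CCc1cc(OC)c(OC)cc1O[C@]1(C(C)=O)C[C@H](CC=C)C(O[Si](C)(C)C)=CC1(OC)OC | intermediate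
13 | (4R,6S)-4-acetyl-6-allyl-4-(2-allyl-4,5-dimethoxyphenoxy)-3-methoxycyclohex-2-en-1-one | C=CCc1cc(OC)c(OC)cc1O[C@]1(C(C)=O)C[C@H](CC=C)C(=O)C=C1OC | intermediate
14 | (4S,6S)-6-allyl-4-(2-allyl-4,5-dimethoxyphenoxy)-4-[(1E)-N-hydroxyethanimidoyl]-3-methoxycyclohex-2-en-1-one | C=CCc1cc(OC)c(OC)cc1O[C@]1(/C(C)=N/O)C[C@H](CC=C)C(=O)C=C1OC | intermediate
15 | (4S,6S)-6-allyl-4-(2-allyl-4,5-dimethoxyphenoxy)-3-methoxy-4-{(1E)-N-[(methylsulfonyl)oxy]ethanimidoyl}cyclohex-2-en-1-one (oxime mesylate, not isolated) | C=CCc1cc(OC)c(OC)cc1O[C@]1(/C(C)=N/OS(C)(=O)=O)C[C@H](CC=C)C(=O)C=C1OC | intermediate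
16 | [(5S)-5-allyl-2-methoxy-4-oxocyclohex-2-en-1-ylidene](2-allyl-4,5-dimethoxyphenyl)oxonium methanesulfonate (ion pair, not isolated) | C=CCc1cc(OC)c(OC)cc1[O+]=C1C[C@H](CC=C)C(=O)C=C1OC.CS(=O)(=O)[O-] | intermediate
17 | (4R,6S)-6-allyl-4-(2-allyl-4,5-dimethoxyphenoxy)-3,4-dimethoxycyclohex-2-en-1-one | C=CCc1cc(OC)c(OC)cc1O[C@]1(OC)C[C@H](CC=C)C(=O)C=C1OC | target

**Step count**
Total: 9 steps. Longest linear sequence: 7 steps (steps 1, 2, 3, 4, 7, 8, 9); the diene arm (steps 5 and 6) joins at step 7.

**Steps most likely to fail**

1. Step 7. The aryl ether oxygen may bind copper too weakly for a rigid chelate, so facial discrimination of the enone could be poor. The Lewis acid could also stop the sequence at the open-chain Michael adduct or degrade the ketene acetal. The fallback uses known chemistry and sets out from 7 and 11. The two are heated without catalyst in toluene at 80–110 °C (thermal Diels–Alder reaction of a 1,1-dimethoxy-3-silyloxydiene with an enone) and worked up with dilute HCl as before. This gives the racemate, that is 13 together with (4S,6R)-4-acetyl-6-allyl-4-(2-allyl-4,5-dimethoxyphenoxy)-3-methoxycyclohex-2-en-1-one F2, the latter through 1-[(1R,5R)-5-allyl-1-(2-allyl-4,5-dimethoxyphenoxy)-2,2-dimethoxy-4-(trimethylsilyloxy)cyclohex-3-en-1-yl]ethan-1-one F1. After the C4-epimeric pair is removed on silica, preparative chromatography on a chiral stationary phase (amylose tris(3,5-dimethylphenylcarbamate)) should separate the enantiomers, and the route is rejoined at 13. The approach changes from asymmetric catalysis to racemic cycloaddition and resolution.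

2. Step 9. Under the basic conditions the aryloxycarbenium ion may lose its C5 proton and tautomerise to a phenol (aromatisation), or methanol may add with poor facial selectivity. The fallback sets out from 13 and generates the same ion at low temperature without base. Baeyer–Villiger oxidation (mCPBA, NaHCO3, CH2Cl2, 0 °C) should move the oxygen-bearing quaternary carbon with retention to give (1S,5S)-5-allyl-1-(2-allyl-4,5-dimethoxyphenoxy)-2-methoxy-4-oxocyclohex-2-en-1-yl acetate F3. Acetate-for-methoxy exchange with MeOSiMe3 and catalytic Me3SiOTf in the presence of 2,6-di-tert-butyl-4-methylpyridine (CH2Cl2, −78 °C) then passes through [(5S)-5-allyl-2-methoxy-4-oxocyclohex-2-en-1-ylidene](2-allyl-4,5-dimethoxyphenyl)oxonium trifluoromethanesulfonate F4 and rejoins the route at 17. This path was not chosen as the main line because the peracid can also epoxidise the two allyl groups.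

3. Step 5. Chloride may dealkylate the dimethoxycarbenium intermediate to the β-keto ester, or the enolisable acid chloride may be dehydrochlorinated instead of acylating. The fallback sets out from 9 and builds the chain by enolate alkylation instead. Acetyl chloride and 9 (2.2 equiv, Et2O, 0 °C) give the parent ketone 4,4-dimethoxybut-3-en-2-one F5. Deprotonation at its methyl group with LiN(i-Pr)2 (THF, −78 °C) gives lithium 4,4-dimethoxybuta-1,3-dien-2-olate F6, and alkylation with allyl bromide rejoins the route at 10.

**Further compounds**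
F1 | step 7 | 1-[(1R,5R)-5-allyl-1-(2-allyl-4,5-dimethoxyphenoxy)-2,2-dimethoxy-4-(trimethylsilyloxy)cyclohex-3-en-1-yl]ethan-1-one | C=CCc1cc(OC)c(OC)cc1O[C@@]1(C(C)=O)C[C@@H](CC=C)C(O[Si](C)(C)C)=CC1(OC)OC
F2 | step 7 | (4S,6R)-4-acetyl-6-allyl-4-(2-allyl-4,5-dimethoxyphenoxy)-3-methoxycyclohex-2-en-1-one | C=CCc1cc(OC)c(OC)cc1O[C@@]1(C(C)=O)C[C@@H](CC=C)C(=O)C=C1OC
F3 | step 9 | (1S,5S)-5-allyl-1-(2-allyl-4,5-dimethoxyphenoxy)-2-methoxy-4-oxocyclohex-2-en-1-yl acetate | C=CCc1cc(OC)c(OC)cc1O[C@]1(OC(C)=O)C[C@H](CC=C)C(=O)C=C1OC
F4 | step 9 | [(5S)-5-allyl-2-methoxy-4-oxocyclohex-2-en-1-ylidene](2-allyl-4,5-dimethoxyphenyl)oxonium trifluoromethanesulfonate | C=CCc1cc(OC)c(OC)cc1[O+]=C1C[C@H](CC=C)C(=O)C=C1OC.[O-]S(=O)(=O)C(F)(F)F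
F5 | step 5 | 4,4-dimethoxybut-3-en-2-one | CC(=O)C=C(OC)OC
F6 | step 5 | lithium 4,4-dimethoxybuta-1,3-dien-2-olate | [Li+].C=C([O-])C=C(OC)OC
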